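Everything rests on not forging the crowded diaryl ether by C–O coupling: ring B is grown on the ring A oxygen instead. In ring B the ether carbon C1' sits between C2' (OH) and C6' (CH2OH), with methyl on C4', so O–C1'–C2'–C3' is an O-alkylated acetone and C4'–C5'–C6' with the CH2OH carbon is an acetopyruvate. One alkoxide-mediated double aldol (3+3) condensation makes C1'–C6' and C3'–C4' and aromatises ring B to the phenol with the ether already in place. The precursor is ring A aryloxyacetone 13: a 2-methoxy-6-(2-oxopropoxy)benzoic acid with the silyl-protected (S)-carbinol chain, its carboxyl deliberately free.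

Key step: step 8

Remarks on the chemistry
- Configuration: the carbinol carbon of the target SMILES is read as (S) (OH > aryl > CH2 > H).
- Precursor design: the ring A carboxyl goes through the key step as a carboxylate, not as an ester. An ester ortho to the O–CH2–C(=O)CH3 arm would be attacked by the very enolate the key step needs (Dieckmann-type 5-(enolexo)-exo-trig closure to a 2-acetylbenzofuran-3-ol). A carboxylate is inert to this, needs no late hydrolysis of a hindered ester, and is left alone by LiBH4.
- Masked ketone and acid sensitivity: the acetonyl arm is carried as a methallyl ether and unmasked oxidatively, so only one ketone is present at the enantioselective reduction. Once the carbinol exists, no step is run in acid, and acidifications at work-up are done cold and only to pH 3–4, because the benzylic C–O bond (ortho OMe, para O-aryl) ionises easily.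

Step 1
Reactants: 1 methyl 2,6-dihydroxybenzoate; 2 3-methylbutanoyl chloride (isovaleryl chloride)
Product: 3 methyl 2,6-dihydroxy-3-(3-methylbutanoyl)benzoate
Conditions: AlCl3 (3.5 equiv), ClCH2CH2Cl, 0 → 60 °C; ice/1 M HCl
Reagents that add atoms: 3-methylbutanoyl chloride (2), CC(C)CC(=O)Cl
Why: Friedel–Crafts acylation (directly or by O-acylation and Fries shift under the same AlCl3) at the only activated positions, C3 and C5, which are equivalent by symmetry and each ortho to one hydroxyl and para to the other; the first acyl group deactivates the ring against a second.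

Step 2
Reactants: 3 methyl 2,6-dihydroxy-3-(3-methylbutanoyl)benzoate; 4 3-chloro-2-methylprop-1-ene (methallyl chloride)
Product: 5 methyl 2-hydroxy-3-(3-methylbutanoyl)-6-[(2-methylprop-2-en-1-yl)oxy]benzoate
Conditions: 4 (1.1 equiv), K2CO3 (1.2 equiv), KI (0.1 equiv), acetone, 56 °C
Reagents that add atoms: 3-chloro-2-methylprop-1-ene (4), C=C(C)CCl
Why: Williamson etherification with about one equivalent of weak base; the C6 hydroxyl is para to the new ketone (more acidic) and has a free ortho position, whereas the C2 hydroxyl is wedged between ketone and ester and held in a strong hydrogen bond, so O6 should be alkylated selectively.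

Step 3
Reactants: 5 methyl 2-hydroxy-3-(3-methylbutanoyl)-6-[(2-methylprop-2-en-1-yl)oxy]benzoate; 6 iodomethane
Product: 7 methyl 2-methoxy-3-(3-methylbutanoyl)-6-[(2-methylprop-2-en-1-yl)oxy]benzoate
Conditions: MeI (3 equiv), K2CO3 (2.5 equiv), DMF, 45 °C (closed vessel)
Reagents that add atoms: iodomethane (6), CI
Why: Williamson O-methylation of the remaining chelated phenol, driven by excess MeI in a dipolar aprotic solvent; carbonate is too weak to enolise the aryl ketone and a Claisen shift of the allylic ether needs far higher temperature.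

Step 4
Reactants: 7 methyl 2-methoxy-3-(3-methylbutanoyl)-6-[(2-methylprop-2-en-1-yl)oxy]benzoate
Product: 8 2-methoxy-3-(3-methylbutanoyl)-6-[(2-methylprop-2-en-1-yl)oxy]benzoic acid
Conditions: KOH (10 equiv), MeOH/H2O (3:1), 80 °C (closed vessel); then 1 M HCl to pH 2
Reagents that add atoms: potassium hydroxide, [K+].[OH-]
Why: saponification of the 2,6-dialkoxybenzoate, slowed but not blocked by the two small ortho oxygen substituents; it is placed before the stereocentre exists, while nothing in the molecule is sensitive to heat or base, and the protic medium cannot isomerise the allylic ether.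

Step 5
Reactants: 8 2-methoxy-3-(3-methylbutanoyl)-6-[(2-methylprop-2-en-1-yl)oxy]benzoic acid
Product: 9 3-[(1S)-1-hydroxy-3-methylbutyl]-2-methoxy-6-[(2-methylprop-2-en-1-yl)oxy]benzoic acid
Conditions: NaOH (1.0 equiv), RuCl[(S,S)-TsDPEN](p-cymene) (1 mol %), HCO2Na (5 equiv), H2O/MeOH (1:1), 40 °C; then KHSO4 to pH 3, 0 °C
Reagents that add atoms: none
Why: Noyori–Ikariya asymmetric transfer hydrogenation of an aryl alkyl ketone; the (S,S)-TsDPEN ruthenium hydride delivers hydride and NH proton through a six-membered transition state in which the aryl ring is held by a CH–π contact to the η6-arene, which should give the (S)-carbinol, while the isolated alkene and the carboxylate are inert and the near-neutral medium avoids benzylic ionisation.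

Step 6
Reactants: 9 3-[(1S)-1-hydroxy-3-methylbutyl]-2-methoxy-6-[(2-methylprop-2-en-1-yl)oxy]benzoic acid; 10 tert-butyl(chloro)dimethylsilane (TBSCl)
Product: 12 3-[(1S)-1-(tert-butyldimethylsilyloxy)-3-methylbutyl]-2-methoxy-6-[(2-methylprop-2-en-1-yl)oxy]benzoic acid, via bis-silylated ester 11 (not isolated)
Conditions: TBSCl (3 equiv), imidazole (6 equiv), DMF, 25 → 40 °C; then K2CO3, MeOH/H2O/THF, 0 °C; cold citric acid to pH 4
Reagents that add atoms: tert-butyl(chloro)dimethylsilane (10), CC(C)(C)[Si](C)(C)Cl
Why: imidazole-promoted silylation of the secondary alcohol (the acid is silylated as well), followed by selective solvolysis of the far more labile silyl ester; the (S) centre is not involved.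

Step 7
Reactants: 12 3-[(1S)-1-(tert-butyldimethylsilyloxy)-3-methylbutyl]-2-methoxy-6-[(2-methylprop-2-en-1-yl)oxy]benzoic acid
Product: 13 3-[(1S)-1-(tert-butyldimethylsilyloxy)-3-methylbutyl]-2-methoxy-6-(2-oxopropoxy)benzoic acid
Conditions: OsO4 (2 mol %), NaIO4 (4 equiv), 2,6-lutidine (3 equiv), 1,4-dioxane/H2O (3:1), 20 °C
Reagents that add atoms: osmium tetroxide (oxygen carrier), O=[Os](=O)(=O)=O; sodium periodate (terminal oxidant), [Na+].[O-]I(=O)(=O)=O
Why: Lemieux–Johnson oxidation, in which OsO4 dihydroxylates the 1,1-disubstituted alkene and periodate cleaves the glycol, turns the methallyl ether into the acetonyl ether under buffered, near-neutral conditions that spare the silyl ether, the arene and the acid.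

Step 8
Reactants: 13 3-[(1S)-1-(tert-butyldimethylsilyloxy)-3-methylbutyl]-2-methoxy-6-(2-oxopropoxy)benzoic acid; 14 ethyl 2,4-dioxopentanoate
Product: 17 6-[2-(ethoxycarbonyl)-6-hydroxy-4-methylphenoxy]-2-methoxy-3-[(1S)-1-(tert-butyldimethylsilyloxy)-3-methylbutyl]benzoic acid, via acyclic enone 15 (not isolated), via cyclic aldol 16 (not isolated)
Conditions: 14 (2 equiv, in portions), NaOEt (4 equiv), EtOH, 3 Å molecular sieves, 0 → 50 °C; then AcOH (4 equiv), 0 °C
Reagents that add atoms: ethyl 2,4-dioxopentanoate (14), CCOC(=O)C(=O)CC(C)=O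
Why: Proposed new method: ethoxide equilibrates the keto carboxylate of 13 to its more stabilised enolate at the aryloxy-bearing CH2 (future C1'), which adds to the ester-flanked C2 carbonyl of 14 (future C6'), and loss of water gives enone 15 with the C1'–C6' bond made. The CH3 end of the former acetone (C3') is then enolised toward C2' and closes on the acetyl carbonyl (C4') in a 6-(enolendo)-exo-trig aldol to give 16, and a second dehydration followed by enolisation of the C2' ketone delivers the phenoxide of 17, an irreversible aromatisation that pulls the reversible aldol steps forward. The closest known reaction type is the alkoxide-mediated (3+3) double aldol condensation of acetone-type ketones with acylpyruvates to 3-hydroxybenzoates; an α-aryloxy ketone as the three-carbon partner is the unproven part, although such ketones react at the O-substituted methylene in Friedländer and Pfitzinger condensations and carbon nucleophiles attack acylpyruvates at the ester-flanked carbonyl in the Guareschi pyridone synthesis. No stereocentre is formed (the carbinol carbon of 16 disappears on dehydration) and the silylated (S) centre carries no acidic hydrogen. The step needs the pairing of OCH2 with C2 and of CH3 with C4 (the reverse pairing would give the 4-aryloxy isomer), which the higher acidity of the O-substituted methylene and the higher electrophilicity of the ester-flanked carbonyl should secure; it also needs the enolate not to be trapped within ring A, which is secured by carrying the ring A carboxyl as a carboxylate that cannot undergo Dieckmann closure.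

Step 9
Reactants: 17 6-[2-(ethoxycarbonyl)-6-hydroxy-4-methylphenoxy]-2-methoxy-3-[(1S)-1-(tert-butyldimethylsilyloxy)-3-methylbutyl]benzoic acid
Product: 18 6-[2-hydroxy-6-(hydroxymethyl)-4-methylphenoxy]-2-methoxy-3-[(1S)-1-(tert-butyldimethylsilyloxy)-3-methylbutyl]benzoic acid
Conditions: LiBH4 (4 equiv), THF, 0 → 40 °C; then aq. NH4Cl and cold citric acid to pH 4
Reagents that add atoms: none
Why: chemoselective ester reduction by LiBH4; acid and phenol are deprotonated first, the resulting carboxylate is not reduced by borohydride and is shielded by two ortho substituents besides, so only the ring B ethyl ester should be reduced to the benzylic alcohol.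

Step 10
Reactants: 18 6-[2-hydroxy-6-(hydroxymethyl)-4-methylphenoxy]-2-methoxy-3-[(1S)-1-(tert-butyldimethylsilyloxy)-3-methylbutyl]benzoic acid
Product: 19 6-[2-hydroxy-6-(hydroxymethyl)-4-methylphenoxy]-3-[(1S)-1-hydroxy-3-methylbutyl]-2-methoxybenzoic acid (CNP0221397.1)
Conditions: TBAF (5 equiv), THF, 25 → 45 °C; then aq. NH4Cl, citrate buffer to pH 3–4, EtOAc extraction
Reagents that add atoms: none
Why: fluoride-induced cleavage of the silyl ether (formation of the strong Si–F bond) under basic, non-ionising conditions, followed by gentle acidification, should release the (S)-carbinol without epimerisation.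

Compound list
1 | methyl 2,6-dihydroxybenzoate | COC(=O)c1c(O)cccc1O | starting material
2 | 3-methylbutanoyl chloride (isovaleryl chloride) | CC(C)CC(=O)Cl | starting material
3 | methyl 2,6-dihydroxy-3-(3-methylbutanoyl)benzoate | COC(=O)c1c(O)c(C(=O)CC(C)C)ccc1O | intermediate
4 | 3-chloro-2-methylprop-1-ene (methallyl chloride) | C=C(C)CCl | starting material
5 | methyl 2-hydroxy-3-(3-methylbutanoyl)-6-[(2-methylprop-2-en-1-yl)oxy]benzoate | COC(=O)c1c(O)c(C(=O)CC(C)C)ccc1OCC(C)=C | intermediate
6 | iodomethane | CI | starting material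
7 | methyl 2-methoxy-3-(3-methylbutanoyl)-6-[(2-methylprop-2-en-1-yl)oxy]benzoate | COC(=O)c1c(OC)c(C(=O)CC(C)C)ccc1OCC(C)=C | intermediate
8 | 2-methoxy-3-(3-methylbutanoyl)-6-[(2-methylprop-2-en-1-yl)oxy]benzoic acid | OC(=O)c1c(OC)c(C(=O)CC(C)C)ccc1OCC(C)=C | intermediate
9 | 3-[(1S)-1-hydroxy-3-methylbutyl]-2-methoxy-6-[(2-methylprop-2-en-1-yl)oxy]benzoic acid | OC(=O)c1c(OC)c([C@@H](O)CC(C)C)ccc1OCC(C)=C | intermediate
10 | tert-butyl(chloro)dimethylsilane (TBSCl) | CC(C)(C)[Si](C)(C)Cl | starting material
11 | bis-silylated ester: tert-butyldimethylsilyl 3-[(1S)-1-(tert-butyldimethylsilyloxy)-3-methylbutyl]-2-methoxy-6-[(2-methylprop-2-en-1-yl)oxy]benzoate | CC(C)(C)[Si](C)(C)OC(=O)c1c(OC)c([C@@H](O[Si](C)(C)C(C)(C)C)CC(C)C)ccc1OCC(C)=C | intermediate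
12 | 3-[(1S)-1-(tert-butyldimethylsilyloxy)-3-methylbutyl]-2-methoxy-6-[(2-methylprop-2-en-1-yl)oxy]benzoic acid | OC(=O)c1c(OC)c([C@@H](O[Si](C)(C)C(C)(C)C)CC(C)C)ccc1OCC(C)=C | intermediate
13 | 3-[(1S)-1-(tert-butyldimethylsilyloxy)-3-methylbutyl]-2-methoxy-6-(2-oxopropoxy)benzoic acid | OC(=O)c1c(OC)c([C@@H](O[Si](C)(C)C(C)(C)C)CC(C)C)ccc1OCC(C)=O | intermediate
14 | ethyl 2,4-dioxopentanoate | CCOC(=O)C(=O)CC(C)=O | starting material
15 | acyclic enone: 6-{[4-(ethoxycarbonyl)-2,6-dioxohept-3-en-3-yl]oxy}-2-methoxy-3-[(1S)-1-(tert-butyldimethylsilyloxy)-3-methylbutyl]benzoic acid (alkene geometry not fixed) | CCOC(=O)C(CC(C)=O)=C(Oc1ccc([C@@H](O[Si](C)(C)C(C)(C)C)CC(C)C)c(OC)c1C(=O)O)C(C)=O | intermediate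
16 | cyclic aldol: 6-{[2-(ethoxycarbonyl)-4-hydroxy-4-methyl-6-oxocyclohex-1-en-1-yl]oxy}-2-methoxy-3-[(1S)-1-(tert-butyldimethylsilyloxy)-3-methylbutyl]benzoic acid (both configurations at the ring carbinol) | CCOC(=O)C1=C(Oc2ccc([C@@H](O[Si](C)(C)C(C)(C)C)CC(C)C)c(OC)c2C(=O)O)C(=O)CC(C)(O)C1 | intermediate
17 | 6-[2-(ethoxycarbonyl)-6-hydroxy-4-methylphenoxy]-2-methoxy-3-[(1S)-1-(tert-butyldimethylsilyloxy)-3-methylbutyl]benzoic acid | OC(=O)c1c(OC)c([C@@H](O[Si](C)(C)C(C)(C)C)CC(C)C)ccc1Oc1c(O)cc(C)cc1C(=O)OCC | intermediate
18 | 6-[2-hydroxy-6-(hydroxymethyl)-4-methylphenoxy]-2-methoxy-3-[(1S)-1-(tert-butyldimethylsilyloxy)-3-methylbutyl]benzoic acid | OC(=O)c1c(OC)c([C@@H](O[Si](C)(C)C(C)(C)C)CC(C)C)ccc1Oc1c(O)cc(C)cc1CO | intermediate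
19 | 6-[2-hydroxy-6-(hydroxymethyl)-4-methylphenoxy]-3-[(1S)-1-hydroxy-3-methylbutyl]-2-methoxybenzoic acid (CNP0221397.1) | COc1c([C@@H](O)CC(C)C)ccc(Oc2c(O)cc(C)cc2CO)c1C(=O)O | target

Total step count: 10. Longest linear sequence: 10 steps (1 → 19); 2, 4, 6, 10 and 14 are purchased reagents.

Steps most likely to fail

1. Step 8 (cyclocondensation). The first, intermolecular aldol may not start because ethoxide turns both partners largely into enolates; the two nucleophilic carbons of 13 may pair with the wrong carbonyl groups of 14; or 14 may be consumed by self-condensation before it is intercepted. The fallback uses known chemistry and attaches a preformed ring B by nucleophilic aromatic substitution; it sets out from 12 and returns at 18. The methallyl ether of 12 is cleaved with Pd(PPh3)4 (zerovalent palladium) and morpholine in THF at 50 °C to give 6-hydroxy-2-methoxy-3-[(1S)-1-(tert-butyldimethylsilyloxy)-3-methylbutyl]benzoic acid F1. Separately, commercial 2-fluoro-5-methylphenol is benzylated (BnBr, K2CO3, DMF) to 2-(benzyloxy)-1-fluoro-4-methylbenzene F2. F2 is lithiated next to fluorine (LiN(iPr)2, THF, −78 °C; the site next to the benzyloxy group is blocked by the methyl group) and formylated with DMF to 3-(benzyloxy)-2-fluoro-5-methylbenzaldehyde F3. The dipotassium salt of F1 displaces the fluoride of F3, which is activated by the ortho formyl group (K2CO3, DMF, 100 °C), to give 6-[2-(benzyloxy)-6-formyl-4-methylphenoxy]-2-methoxy-3-[(1S)-1-(tert-butyldimethylsilyloxy)-3-methylbutyl]benzoic acid F4. NaBH4 in MeOH/THF at 0 °C reduces the aldehyde to 6-[2-(benzyloxy)-6-(hydroxymethyl)-4-methylphenoxy]-2-methoxy-3-[(1S)-1-(tert-butyldimethylsilyloxy)-3-methylbutyl]benzoic acid F5. Hydrogenolysis of the benzyl ether (H2, Pd/C, EtOAc, 20 °C) then gives 18.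

2. Step 5 (asymmetric transfer hydrogenation). Facial selectivity may be eroded by the ortho methoxy group and the branched alkyl chain, or turnover may be slow for the carboxylate salt. The fallback changes both the mode of stereoinduction and the order of events; it sets out from keto ester 7 and returns at 9. Oxazaborolidine-catalysed reduction of 7 ((R)-2-methyl-CBS-oxazaborolidine, catecholborane, toluene, −78 °C; catecholborane leaves the 1,1-disubstituted alkene and the ester alone at this temperature) should give methyl 3-[(1S)-1-hydroxy-3-methylbutyl]-2-methoxy-6-[(2-methylprop-2-en-1-yl)oxy]benzoate F6. After removal of boron residues, F6 is saponified under the conditions of step 4, with acidification only to pH 3 at 0 °C, to give 9.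

3. Step 2 (site-selective O-alkylation). Over-alkylation through the dianion, or alkylation at the wrong hydroxyl, would erode the supply of 5. The fallback is a Mitsunobu etherification of 3 with 2-methylprop-2-en-1-ol (PPh3, DIAD, THF, 0 → 20 °C). Only the more acidic and less hindered C6 phenol is activated as the ion pair, and no dianion can form. It sets out from 3, makes no new compound (F0) and returns at 5.

Further compounds
F1 | step 8 | 6-hydroxy-2-methoxy-3-[(1S)-1-(tert-butyldimethylsilyloxy)-3-methylbutyl]benzoic acid | OC(=O)c1c(OC)c([C@@H](O[Si](C)(C)C(C)(C)C)CC(C)C)ccc1O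
F2 | step 8 | 2-(benzyloxy)-1-fluoro-4-methylbenzene | Cc1ccc(F)c(OCc2ccccc2)c1
F3 | step 8 | 3-(benzyloxy)-2-fluoro-5-methylbenzaldehyde | Cc1cc(C=O)c(F)c(OCc2ccccc2)c1
F4 | step 8 | 6-[2-(benzyloxy)-6-formyl-4-methylphenoxy]-2-methoxy-3-[(1S)-1-(tert-butyldimethylsilyloxy)-3-methylbutyl]benzoic acid | OC(=O)c1c(OC)c([C@@H](O[Si](C)(C)C(C)(C)C)CC(C)C)ccc1Oc1c(OCc2ccccc2)cc(C)cc1C=O
F5 | step 8 | 6-[2-(benzyloxy)-6-(hydroxymethyl)-4-methylphenoxy]-2-methoxy-3-[(1S)-1-(tert-butyldimethylsilyloxy)-3-methylbutyl]benzoic acid | OC(=O)c1c(OC)c([C@@H](O[Si](C)(C)C(C)(C)C)CC(C)C)ccc1Oc1c(OCc2ccccc2)cc(C)cc1CO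
F6 | step 5 | methyl 3-[(1S)-1-hydroxy-3-methylbutyl]-2-methoxy-6-[(2-methylprop-2-en-1-yl)oxy]benzoate | COC(=O)c1c(OC)c([C@@H](O)CC(C)C)ccc1OCC(C)=C
F0 | step 2 | none | none
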